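The alder run gave me a clock for a reversible approach to a level, and I wanted that clock before guessing at any hotter or colder flask.

| setting | elm | larch | alder | Tuesday's | Wednesday's | Thursday's | Sunday's |
|---|---|---|---|---|---|---|---|
| starting material | 10 mM | 10 mM | 15 mM | 10 mM | 10 mM | 10 mM | 10 mM |
| free catalyst | 0.62 mM | 0.97 mM | 0.44 mM | 0.44 mM | 0.44 mM | 0.44 mM | 0.44 mM |
| temperature | 22 °C | 72 °C | 22 °C | 60 °C | 90 °C | 0 °C | 30 °C |
| remark | run made earlier | run made earlier | run made earlier |  |  |  |  |
| time |  |  |  | 3.0 min | 3.0 min | 3.0 min | 3.0 min |

elm run (percent of the starting material charged)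

| time / min | target / % | starting material / % |
|---|---|---|
| 5.00 | 43.7 | 53.5 |
| 12.0 | 61.5 | 36.0 |
| 15.0 | 63.1 | 32.1 |
| 25.0 | 66.7 | 28.7 |

larch run (percent of the starting material charged)

| time / s | target / % | starting material / % |
|---|---|---|
| 30.0 | 26.9 | 48.3 |
| 60.0 | 29.1 | 33.4 |
| 80.0 | 26.9 | 24.3 |
| 120 | 29.6 | 16.0 |

alder run (percent of the starting material charged)

| time / min | target / % | starting material / % |
|---|---|---|
| 1.50 | 15.2 | 84.4 |
| 4.00 | 29.9 | 68.6 |
| 10.0 | 50.9 | 44.9 |
| 25.0 | 63.3 | 31.9 |

(standard deviation of a reading: 1 percentage point)

- which flask leads in amount of target, in percent of the starting material charged ("all alike" within 1.5 percentage points) (Tuesday's / Wednesday's / Thursday's / Sunday's / all alike)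
- how much target is there at the end, in percent of the starting material charged: Tuesday's
- how much target is there at the end, in percent of the starting material charged: Wednesday's
- how much target is there at the end, in percent of the starting material charged: Thursday's
- how much target is there at the end, in percent of the starting material charged: Sunday's

- the numbers in the tables scatter with a standard deviation of 1 percentage point

I took the level L from elm's last reading of target, 66.7%, and let the gap between target and L shrink exponentially, the pseudo-first-order picture with the catalyst as a constant factor. Alder's reading of 29.9% at 4.00 min then gave an approach rate λ of 0.149 /min. I worked in powers of ten, and so carried the decade time D, the minutes in which the gap to the level shrinks tenfold at 0.44 mM free catalyst and 22 °C: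

D = ln(10)/λ = 15.5 min

y(t) = L · (1 − 10^(−t/D))

The curve starts along a tangent worth 29.8% in 3.0 min, and that tangent meets the level at its knee, 6.71 min. I scaled D inversely with catalyst to test it on elm, and the line gave 43.3% at 5.00 min against the reading of 43.7%. At 3.0 min the curve stands at 24.0%, below the tangent.

So I expected Thursday's, colder, to fall below that figure, and Sunday's, warmer, to rise above it. The larch run set a second mark: its readings of target stayed flat around 28.1% while its readings of starting material fell from 48.3% to 16.0%. Tuesday's and Wednesday's carry about half of larch's catalyst, so I held that plateau as their ceiling. Scaled by that catalyst ratio, the plateau came to 12.8%, below the 24.0% of my line, and although Tuesday's runs colder than larch, this was my ground, a judgement, for choosing Sunday's as my leader.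

The forecast named Tuesday's, with 33%, 6%, 15% and 30% for Tuesday's, Wednesday's, Thursday's and Sunday's, and called the first “near the optimum”, where I differed.

The flasks gave 26.2%, 9.61%, 7.42% and 32.9% in that order, so Sunday's led.

    starting material + free catalyst ⇌ target + free catalyst, rate k1*[starting material]*[free catalyst] forward; the back reaction follows from the equilibrium constant (K = 0.580, k = 120 /M/s, Ea = 44.0 kJ/mol, ΔH = −19.0 kJ/mol)
    starting material ⇌ isomer of the product A (K = 11.0, k = 0.0580 /s, Ea = 91.0 kJ/mol, ΔH = −90.0 kJ/mol)
    starting material + free catalyst ⇌ isomer of the product B + free catalyst, rate k3*[starting material]*[free catalyst] forward; the back reaction follows from the equilibrium constant (K = 1.30, k = 12.0 /M/s, Ea = 67.0 kJ/mol, ΔH = −64.0 kJ/mol)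
    free catalyst → spent catalyst (k = 0.400 /s, Ea = 85.0 kJ/mol)
    (constants at 90 °C)

The neighbouring flask repeats Thursday's recipe at 25 °C, warmer than alder's 22 °C. With L and D unchanged, my line gives it 24.0%, and its target came in above that figure. Held to the same L, its target corresponds to a decade time of 12.5 min, shorter than D. At 3.00 min, the neighbouring flask held 28.2% target beside 70.0% starting material.

(The runs come from a simulation for substances that don't exist; scatter was added.)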